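The flavone is cut through ring C at O1–C8a and C4–C4a, the two bonds that tie the pyranone to neighbouring carbons of ring A. Those two carbons are taken as an aryne that carries the 7-oxygen para to C4a and a removable chlorine at C5. In one operation the oxygen of an α-benzyloxy β-ketoester enolate arylates at C8a and the aryl anion left at C4a is acylated by the ester, which closes ring C with the 3-oxygen and ring B already in place. The aryne precursor is a chloro-substituted ortho-silyl aryl triflate made from 4-(benzyloxy)phenol; the ketoester comes from O-benzylvanillic acid. Hydrogenolysis and sulfation finish the route.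

Key step: step 5

Remarks on the chemistry:
- 4-(Benzyloxy)-3-methoxybenzoic acid (7) is assumed to be a catalogue compound; otherwise it is one operation from vanillic acid (benzylation with in situ ester hydrolysis).
- The target is drawn as the free tris(hydrogen sulfate). It is released from its pyridinium salt on an acid resin in the cold and should be kept cold or neutralised to the trisodium salt for storage, because aryl hydrogen sulfates hydrolyse under their own acidity.

Step 1
Reactants: 1 4-(benzyloxy)phenol
Product: 2 4-(benzyloxy)-2-chlorophenol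
Conditions: SO2Cl2 (1.0 equiv), CH2Cl2, 0 °C → rt
Reagents that add atoms: sulfuryl chloride, O=S(=O)(Cl)Cl
Why: Electrophilic aromatic chlorination: the free hydroxyl is the strongest director and its para position is blocked, so one equivalent of sulfuryl chloride should chlorinate ortho to OH while the benzyl ether stays intact under these mild, initiator-free conditions.

Step 2
Reactants: 2 4-(benzyloxy)-2-chlorophenol
Product: 3 4-(benzyloxy)-2-bromo-6-chlorophenol
Conditions: NBS (1.0 equiv), i-Pr2NH (10 mol%), CH2Cl2, 0 °C
Reagents that add atoms: N-bromosuccinimide, O=C1CCC(=O)N1Br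
Why: Amine-mediated ortho-bromination of a phenol: the N-bromoamine formed from NBS and the secondary amine is delivered through a hydrogen bond to the phenol, so bromine should enter the one free position ortho to OH in preference to the positions next to the benzyloxy group.

Step 3
Reactants: 3 4-(benzyloxy)-2-bromo-6-chlorophenol
Product: 6 4-(benzyloxy)-2-chloro-6-(trimethylsilyl)phenyl trifluoromethanesulfonate, via aryl silyl ether 4 (not isolated), via lithium silylphenoxide 5 (not isolated)
Conditions: HN(SiMe3)2, THF, 70 °C, then evaporate; n-BuLi (1.1 equiv), THF, –100 → –80 °C; Tf2O (1.2 equiv), –100 °C → rt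
Reagents that add atoms: hexamethyldisilazane, C[Si](C)(C)N[Si](C)(C)C; trifluoromethanesulfonic anhydride, O=S(=O)(OS(=O)(=O)C(F)(F)F)C(F)(F)F
Why: O-Silylation, bromine–lithium exchange and retro-Brook rearrangement (1,3 shift of silicon from oxygen to carbon), then O-triflation of the phenoxide: at –100 °C exchange at bromine outruns exchange at chlorine and benzylic deprotonation, and the aryllithium lies meta to chlorine, so it cannot expel halide.

Step 4
Reactants: 7 4-(benzyloxy)-3-methoxybenzoic acid; 8 methyl 2-(benzyloxy)acetate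
Product: 11 methyl 2-(benzyloxy)-3-[4-(benzyloxy)-3-methoxyphenyl]-3-oxopropanoate (racemic), via acid chloride 9 (not isolated), via lithium ester enolate 10 (not isolated)
Conditions: 7, (COCl)2 (1.3 equiv), DMF (cat.), CH2Cl2, 0 °C → rt, evaporate; 8 (2.1 equiv), LiN(SiMe3)2 (2.1 equiv), THF, –78 °C; then 9 in THF, –78 → 0 °C; 1 M HCl
Reagents that add atoms: none
Why: Crossed Claisen condensation by C-acylation of an ester lithium enolate with an aroyl chloride that cannot enolise: the second equivalent of enolate deprotonates the more acidic β-ketoester as it forms, which prevents a second acylation, and the new centre is left racemic and enolisable.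

Step 5
Reactants: 6 4-(benzyloxy)-2-chloro-6-(trimethylsilyl)phenyl trifluoromethanesulfonate; 11 methyl 2-(benzyloxy)-3-[4-(benzyloxy)-3-methoxyphenyl]-3-oxopropanoate
Product: 15 3,7-bis(benzyloxy)-2-[4-(benzyloxy)-3-methoxyphenyl]-5-chloro-4H-chromen-4-one, via caesium enolate 12 (not isolated), via chloroaryne 13 (not isolated), via aryl caesium adduct 14 (not isolated)
Conditions: 11 (1.0 equiv), anhydrous CsF (4 equiv), THF, 65 °C; 6 (1.5 equiv) added slowly
Reagents that add atoms: none
Why: Proposed new method: fluoride removes the silyl group of 6 and triflate leaves, giving aryne 13, whose C–Cl bond polarises the strained triple bond so that a nucleophile adds at the carbon meta to chlorine and the charge develops next to the halogen. The caesium enolate 12 is expected to attack through its ketone-derived oxygen, because its central carbon carries three substituents (aroyl, ester, benzyloxy) and is shielded; this forms O1–C8a and leaves the aryl anion 14 at C4a. Because the chelated, U-shaped enolate holds that oxygen cis to the methyl ester, the anion should close ring C by 6-exo-trig addition to the ester carbonyl and loss of methoxide, forming C4–C4a and the pyranone. The closest known reactions are the fluoride-induced coupling of arynes with salicylate esters to xanthones (O-arylation, then intramolecular acyl substitution) and the acyl-alkylation of arynes by β-ketoesters, which is the competing carbon-arylation path. No stereocentre is formed; the step needs regioselectivity, secured by the C5 chlorine, and oxygen over carbon arylation, which the fully substituted enolate carbon and the loosely ion-paired caesium enolate in THF are meant to secure. The released methoxide regenerates the enolate, so fluoride is consumed only in making the aryne.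

Step 6
Reactants: 15 3,7-bis(benzyloxy)-2-[4-(benzyloxy)-3-methoxyphenyl]-5-chloro-4H-chromen-4-one
Product: 16 3,7-dihydroxy-2-(4-hydroxy-3-methoxyphenyl)-4H-chromen-4-one (geraldol)
Conditions: H2 (1 atm), Pd/C (10% Pd), THF–MeOH, rt; then Et3N (2 equiv), H2 (1 atm), same flask, rt
Reagents that add atoms: none
Why: Palladium-catalysed hydrogenolysis of three aryl benzyl ethers, followed in the same flask by base-assisted hydrodechlorination of the aryl chloride activated by the ortho carbonyl; the amine is added only after debenzylation because amines slow benzyl ether cleavage on palladium, and the tetrasubstituted C2=C3 bond and the aryl methyl ether are not expected to react at 1 atm.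

Step 7
Reactants: 16 3,7-dihydroxy-2-(4-hydroxy-3-methoxyphenyl)-4H-chromen-4-one
Product: 18 2-[3-methoxy-4-(sulfooxy)phenyl]-4-oxo-4H-chromene-3,7-diyl bis(hydrogen sulfate) (target), via tris(pyridinium) trisulfate 17 (not isolated)
Conditions: SO3·pyridine (12 equiv), pyridine, 60 °C; MeOH quench; Sephadex LH-20 (MeOH–H2O); sulfonic acid resin (H+ form), H2O, 0 °C; freeze-dry
Reagents that add atoms: sulfur trioxide–pyridine complex, O=S(=O)([O-])[n+]1ccccc1
Why: O-Sulfation of phenolic and enolic hydroxyls with a sulfur trioxide–amine complex: a large excess and moderate heat should drive the least reactive 3-OH (hydrogen-bonded to the C4 carbonyl) to completion, there being no 5-OH to resist, and cold cation exchange converts the pyridinium salt into the free acid.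

Compound list

1 | 4-(benzyloxy)phenol | Oc1ccc(OCc2ccccc2)cc1 | starting material
2 | 4-(benzyloxy)-2-chlorophenol | Oc1ccc(OCc2ccccc2)cc1Cl | intermediate
3 | 4-(benzyloxy)-2-bromo-6-chlorophenol | Oc1c(Br)cc(OCc2ccccc2)cc1Cl | intermediate
4 | [4-(benzyloxy)-2-bromo-6-chlorophenoxy]trimethylsilane (formed in the flask) | C[Si](C)(C)Oc1c(Br)cc(OCc2ccccc2)cc1Cl | intermediate
5 | lithium 4-(benzyloxy)-2-chloro-6-(trimethylsilyl)phenolate (formed in the flask) | [Li+].[O-]c1c(Cl)cc(OCc2ccccc2)cc1[Si](C)(C)C | intermediate
6 | 4-(benzyloxy)-2-chloro-6-(trimethylsilyl)phenyl trifluoromethanesulfonate | C[Si](C)(C)c1cc(OCc2ccccc2)cc(Cl)c1OS(=O)(=O)C(F)(F)F | intermediate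
7 | 4-(benzyloxy)-3-methoxybenzoic acid | COc1cc(C(=O)O)ccc1OCc1ccccc1 | starting material
8 | methyl 2-(benzyloxy)acetate | COC(=O)COCc1ccccc1 | starting material
9 | 4-(benzyloxy)-3-methoxybenzoyl chloride (used crude) | COc1cc(C(=O)Cl)ccc1OCc1ccccc1 | intermediate
10 | lithium enolate of methyl 2-(benzyloxy)acetate (formed in the flask; enolate geometry not defined) | [Li+].[O-]C(OC)=COCc1ccccc1 | intermediate
11 | methyl 2-(benzyloxy)-3-[4-(benzyloxy)-3-methoxyphenyl]-3-oxopropanoate (racemic) | COC(=O)C(OCc1ccccc1)C(=O)c1ccc(OCc2ccccc2)c(OC)c1 | intermediate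
12 | caesium enolate of 11, chelated form with the enolate oxygen cis to the ester (formed in the flask) | [Cs+].[O-]/C(c1ccc(OCc2ccccc2)c(OC)c1)=C(\C(=O)OC)OCc1ccccc1 | intermediate
13 | 5-(benzyloxy)-3-chlorobenzyne (formed in the flask) | ClC1=CC(OCc2ccccc2)=CC#C1 | intermediate
14 | aryl caesium O-arylation adduct: methyl 2-(benzyloxy)-3-[4-(benzyloxy)-3-methoxyphenyl]-3-[5-(benzyloxy)-3-chloro-2-caesiophenoxy]prop-2-enoate, aryloxy group cis to the ester (formed in the flask) | COC(=O)/C(OCc1ccccc1)=C(\Oc1cc(OCc2ccccc2)cc(Cl)c1[Cs])c1ccc(OCc2ccccc2)c(OC)c1 | intermediate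
15 | 3,7-bis(benzyloxy)-2-[4-(benzyloxy)-3-methoxyphenyl]-5-chloro-4H-chromen-4-one | COc1cc(-c2oc3cc(OCc4ccccc4)cc(Cl)c3c(=O)c2OCc2ccccc2)ccc1OCc1ccccc1 | intermediate
16 | 3,7-dihydroxy-2-(4-hydroxy-3-methoxyphenyl)-4H-chromen-4-one (geraldol) | COc1cc(-c2oc3cc(O)ccc3c(=O)c2O)ccc1O | intermediate
17 | tris(pyridinium) 2-(3-methoxy-4-sulfonatooxyphenyl)-4-oxo-4H-chromene-3,7-diyl disulfate (formed in the flask) | COc1cc(-c2oc3cc(OS(=O)(=O)[O-])ccc3c(=O)c2OS(=O)(=O)[O-])ccc1OS(=O)(=O)[O-].c1cc[nH+]cc1.c1cc[nH+]cc1.c1cc[nH+]cc1 | intermediate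
18 | 2-[3-methoxy-4-(sulfooxy)phenyl]-4-oxo-4H-chromene-3,7-diyl bis(hydrogen sulfate) | COc1cc(-c2oc3cc(OS(=O)(=O)O)ccc3c(=O)c2OS(=O)(=O)O)ccc1OS(=O)(=O)O | target

Total step count: 7. Longest linear sequence: 6 steps (steps 1, 2, 3, 5, 6, 7); the ketoester branch (step 4) joins at step 5.

Steps most likely to fail

1. Step 5 (proposed new method). The enolate may arylate at carbon instead of oxygen, after which the aryl anion attacks the ketone and the acyl-alkylation path takes over. The aryl anion may also be protonated before it reaches the ester, or the ortho-chloroaryl anion may lose chloride. The fallback uses known chemistry, sets out from 7 through its chloride 9, and does not need the aryne.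
   - Acylation of commercial 1-[4-(benzyloxy)-2-hydroxyphenyl]ethanone with 9 (pyridine, CH2Cl2) should give 2-acetyl-5-(benzyloxy)phenyl 4-(benzyloxy)-3-methoxybenzoate F1.
   - Baker–Venkataraman rearrangement (KOH, pyridine, 50 °C) should give 1-[4-(benzyloxy)-2-hydroxyphenyl]-3-[4-(benzyloxy)-3-methoxyphenyl]propane-1,3-dione F2.
   - Acid-catalysed cyclodehydration (TsOH cat., toluene, reflux) should give 7-(benzyloxy)-2-[4-(benzyloxy)-3-methoxyphenyl]-4H-chromen-4-one F3.
   - Epoxidation of the C2=C3 bond with dimethyldioxirane (acetone–CH2Cl2, 0 °C) and acid-induced opening of the epoxide (TsOH cat.) should give 7-(benzyloxy)-2-[4-(benzyloxy)-3-methoxyphenyl]-3-hydroxy-4H-chromen-4-one F4.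
   - Hydrogenolysis (H2, Pd/C, THF–MeOH) returns to the route at 16.

2. Step 6. Hydrodechlorination may stall on a catalyst surface loaded with phenolic product and amine, or prolonged exposure may begin to reduce ring C. The fallback sets out from 15 and separates the two reductions. A homogeneous transfer hydrodechlorination (Pd(OAc)2, tricyclohexylphosphine, HCO2Na, DMF, 90 °C), which leaves benzyl ethers alone, should give 3,7-bis(benzyloxy)-2-[4-(benzyloxy)-3-methoxyphenyl]-4H-chromen-4-one F5. Plain hydrogenolysis without amine (H2, Pd/C, THF–MeOH, rt) then returns to the route at 16.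

3. Step 7. Sulfation may stop short at the hydrogen-bonded 3-hydroxyl, and sulfate may be lost during the acidic, aqueous isolation of a very polar product. The fallback sets out from 16 and uses protected sulfate esters that can be purified on silica.
   - 2,2,2-Trichloroethyl chlorosulfate with Et3N and 4-(dimethylamino)pyridine in THF should give 2-{3-methoxy-4-[(2,2,2-trichloroethoxy)sulfonyloxy]phenyl}-4-oxo-4H-chromene-3,7-diyl bis(2,2,2-trichloroethyl) bis(sulfate) F6.
   - Reductive removal of the trichloroethyl groups (Zn, HCO2NH4, MeOH, rt) should give the tris(ammonium) trisulfate F7.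
   - Cold passage through the acid resin returns to the route at 18.

Further compounds
F1 | step 5 | 2-acetyl-5-(benzyloxy)phenyl 4-(benzyloxy)-3-methoxybenzoate | CC(=O)c1ccc(OCc2ccccc2)cc1OC(=O)c1ccc(OCc2ccccc2)c(OC)c1
F2 | step 5 | 1-[4-(benzyloxy)-2-hydroxyphenyl]-3-[4-(benzyloxy)-3-methoxyphenyl]propane-1,3-dione | O=C(CC(=O)c1ccc(OCc2ccccc2)c(OC)c1)c1ccc(OCc2ccccc2)cc1O
F3 | step 5 | 7-(benzyloxy)-2-[4-(benzyloxy)-3-methoxyphenyl]-4H-chromen-4-one | COc1cc(-c2cc(=O)c3ccc(OCc4ccccc4)cc3o2)ccc1OCc1ccccc1
F4 | step 5 | 7-(benzyloxy)-2-[4-(benzyloxy)-3-methoxyphenyl]-3-hydroxy-4H-chromen-4-one | COc1cc(-c2oc3cc(OCc4ccccc4)ccc3c(=O)c2O)ccc1OCc1ccccc1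
F5 | step 6 | 3,7-bis(benzyloxy)-2-[4-(benzyloxy)-3-methoxyphenyl]-4H-chromen-4-one | COc1cc(-c2oc3cc(OCc4ccccc4)ccc3c(=O)c2OCc2ccccc2)ccc1OCc1ccccc1
F6 | step 7 | 2-{3-methoxy-4-[(2,2,2-trichloroethoxy)sulfonyloxy]phenyl}-4-oxo-4H-chromene-3,7-diyl bis(2,2,2-trichloroethyl) bis(sulfate) | COc1cc(-c2oc3cc(OS(=O)(=O)OCC(Cl)(Cl)Cl)ccc3c(=O)c2OS(=O)(=O)OCC(Cl)(Cl)Cl)ccc1OS(=O)(=O)OCC(Cl)(Cl)Cl
F7 | step 7 | tris(ammonium) 2-(3-methoxy-4-sulfonatooxyphenyl)-4-oxo-4H-chromene-3,7-diyl disulfate | COc1cc(-c2oc3cc(OS(=O)(=O)[O-])ccc3c(=O)c2OS(=O)(=O)[O-])ccc1OS(=O)(=O)[O-].[NH4+].[NH4+].[NH4+]
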